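**Retrosynthetic overview**

- Numbering: C1 is the quaternary carbinol carbon, C2 the CH–OAc carbon, C3 the CH–OBz carbon next to it, C4=C5 the alkene, C6 the other CH–OBz carbon, C7 the CH2OBz carbon. The strategy rests on the cyclohexene ring carrying the tertiary C1–OH cis to the C2 oxygen and trans to the C6 benzoate, which is the imprint of a C1–C6 oxirane syn to C2–OH that has been opened at allylic C6.
- Late disconnections: the C3–O benzoate (Mitsunobu inversion of the one centre that the chiral pool delivers with the wrong sense), the C2 acetate, then the C6–O benzoate (anti opening of the vinyl oxirane by benzoic acid).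
- Key disconnection: the C1–O and C6–O bonds of the oxirane, made by epoxidation of the C1=C6 alkene of a dienol under direction of the free C2 hydroxyl.
- The dienol comes from the cis-dihydrodiol of bromobenzene: its two carbinol carbons become C2 and C3, and its C–Br carbon becomes C1 and receives C7 by Stille hydroxymethylation.
- Ring order: the six-membered carbocycle is taken intact from the dearomatised arene; the only ring formed is the oxirane (step 4), which is opened again in step 5.

Key step: step 4

Remark: the hydroxyl of 1 remote from bromine is assumed to silylate first, because the bromine screens its neighbour. The labels C1–C7 defined above are used for every intermediate. C2 is acetylated before C3 is unmasked so that C3–OH is the only secondary hydroxyl present in the Mitsunobu step.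

**Step 1**
Reactants: 1 (1S,2S)-3-bromocyclohexa-3,5-diene-1,2-diol
Product: 2 (1S,6S)-2-bromo-6-[(tert-butyldimethylsilyl)oxy]cyclohexa-2,4-dien-1-ol (C3–O silyl ether, C2–OH free)
Conditions: TBSCl (1.05 equiv), imidazole, DMF, −10 °C
Reagents that add atoms: tert-butyldimethylsilyl chloride, CC(C)(C)[Si](C)(C)Cl
Why: Regioselective O-silylation, in which the bulky silyl chloride should take the C3 hydroxyl because the C2 hydroxyl is screened by the adjacent C–Br bond; no stereocentre is touched.

**Step 2**
Reactants: 2 (1S,6S)-2-bromo-6-[(tert-butyldimethylsilyl)oxy]cyclohexa-2,4-dien-1-ol; 3 (tributylstannyl)methanol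
Product: 4 (1R,6S)-6-[(tert-butyldimethylsilyl)oxy]-2-(hydroxymethyl)cyclohexa-2,4-dien-1-ol
Conditions: Pd(PPh3)4 (5 mol %), dioxane (degassed, dilute), 80 °C
Reagents that add atoms: none
Why: Stille cross-coupling, in which zerovalent palladium inserts into the vinylic C1–Br bond, the hydroxymethyl group is transferred from tin in preference to butyl, and reductive elimination forms the C1–C7 bond without touching C2, C3 or the silyl ether.

**Step 3**
Reactants: 4 (1R,6S)-6-[(tert-butyldimethylsilyl)oxy]-2-(hydroxymethyl)cyclohexa-2,4-dien-1-ol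
Product: 5 [(5S,6R)-5-[(tert-butyldimethylsilyl)oxy]-6-hydroxycyclohexa-1,3-dien-1-yl]methyl benzoate
Conditions: BzCl (1.05 equiv), 2,4,6-collidine, CH2Cl2, −78 to −40 °C
Reagents that add atoms: benzoyl chloride, O=C(Cl)c1ccccc1
Why: Chemoselective O-benzoylation with an acyl chloride and a hindered pyridine base, which at low temperature should acylate the primary C7 hydroxyl and leave the secondary C2 hydroxyl (flanked by C1 and the cis silyl ether) free as the directing group for step 4.

**Step 4**
Reactants: 5 [(5S,6R)-5-[(tert-butyldimethylsilyl)oxy]-6-hydroxycyclohexa-1,3-dien-1-yl]methyl benzoate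
Product: 6 [(1S,2S,3S,6R)-3-[(tert-butyldimethylsilyl)oxy]-2-hydroxy-7-oxabicyclo[4.1.0]hept-4-en-1-yl]methyl benzoate (C1–C6 oxirane syn to C2–OH)
Conditions: VO(acac)2 (5 mol %), t-BuOOH (anhydrous, in decane, 1.5 equiv), CH2Cl2, 0 °C to rt
Reagents that add atoms: tert-butyl hydroperoxide, CC(C)(C)OO
Why: This is a hydroxyl-directed vanadium-catalysed epoxidation of a cyclic allylic alcohol: t-BuOOH oxidises VO(acac)2 to a pentavalent vanadium oxo species that binds the C2 alkoxide and the tert-butylperoxide on one metal centre, and the peroxide oxygen is passed to the neighbouring C1=C6 π-bond inside that complex. The oxirane, the only ring formed, closes by concerted intramolecular oxygen-atom transfer, with the C1–O and C6–O bonds made in one event on the face that carries the C2 oxygen. Both new stereocentres, quaternary C1 and C6, are therefore set by the existing C2 carbinol centre through the vanadate ester, and the cis ring fusion ties C6 to C1. The step needs site selectivity between C1=C6 and C4=C5: only C1=C6 is allylic to a free hydroxyl and it is the more substituted alkene, whereas C4=C5 is merely homoallylic to C2–OH and its own allylic oxygen at C3 is capped as a silyl ether that cannot bind vanadium. Facial selectivity comes from the same coordination, which should override the steric bias of the C3 silyl ether on that face; running at 0 °C with anhydrous oxidant should keep oxidation of the C2 carbinol and acid-triggered aromatisation of the dienol slow.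

**Step 5**
Reactants: 6 [(1S,2S,3S,6R)-3-[(tert-butyldimethylsilyl)oxy]-2-hydroxy-7-oxabicyclo[4.1.0]hept-4-en-1-yl]methyl benzoate; 7 benzoic acid
Product: 8 [(1S,2S,5S,6S)-2-(benzoyloxy)-5-[(tert-butyldimethylsilyl)oxy]-1,6-dihydroxycyclohex-3-en-1-yl]methyl benzoate
Conditions: Ti(OiPr)4 (1.5 equiv), PhCO2H (2 equiv), CH2Cl2, rt; aq. tartaric acid work-up
Reagents that add atoms: none
Why: Titanium-mediated regioselective opening of a 2,3-epoxy alcohol by a carboxylic acid, in which tetravalent titanium chelated between the C2 alkoxide and the oxirane oxygen activates the C6–O bond (also allylic, while C1 is fully substituted), so benzoate should attack C6 in an SN2 manner from the face opposite the oxirane, with inversion, leaving C1–OH on the C2–OH face and the C6 benzoate trans to it.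

**Step 6**
Reactants: 8 [(1S,2S,5S,6S)-2-(benzoyloxy)-5-[(tert-butyldimethylsilyl)oxy]-1,6-dihydroxycyclohex-3-en-1-yl]methyl benzoate
Product: 9 [(1R,2S,5S,6S)-6-(acetyloxy)-2-(benzoyloxy)-5-[(tert-butyldimethylsilyl)oxy]-1-hydroxycyclohex-3-en-1-yl]methyl benzoate
Conditions: Ac2O, pyridine, DMAP (cat.), CH2Cl2, 0 °C to rt
Reagents that add atoms: acetic anhydride, CC(=O)OC(C)=O
Why: DMAP-catalysed O-acetylation, in which only the secondary C2 hydroxyl should be acylated because the C1 hydroxyl is tertiary and buried between three substituted carbons; stereocentres are untouched.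

**Step 7**
Reactants: 9 [(1R,2S,5S,6S)-6-(acetyloxy)-2-(benzoyloxy)-5-[(tert-butyldimethylsilyl)oxy]-1-hydroxycyclohex-3-en-1-yl]methyl benzoate
Product: 10 [(1R,2S,5S,6S)-6-(acetyloxy)-2-(benzoyloxy)-1,5-dihydroxycyclohex-3-en-1-yl]methyl benzoate
Conditions: HF·pyridine, pyridine, THF, 0 °C to rt
Reagents that add atoms: none
Why: Fluoride-mediated desilylation, in which mildly acidic HF·pyridine cleaves the secondary silyl ether through Si–F bond formation without generating a free alkoxide, so the C2 acetyl group should not migrate to the cis C3 oxygen and the three esters should survive.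

**Step 8**
Reactants: 10 [(1R,2S,5S,6S)-6-(acetyloxy)-2-(benzoyloxy)-1,5-dihydroxycyclohex-3-en-1-yl]methyl benzoate; 7 benzoic acid
Product: 11 [(1R,2S,5R,6S)-6-(acetyloxy)-2,5-bis(benzoyloxy)-1-hydroxycyclohex-3-en-1-yl]methyl benzoate (target)
Conditions: PPh3, DIAD, PhCO2H, toluene, 0 °C to rt
Reagents that add atoms: none
Why: Mitsunobu reaction, in which the C3 hydroxyl (the only secondary one; the tertiary C1 hydroxyl is inert) is activated as an oxyphosphonium ion and displaced by benzoate in an SN2 step with inversion, placing the C3 benzoate trans to the C2 acetate; the cis acetate cannot participate from the rear.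

**Compound list**

1 | (1S,2S)-3-bromocyclohexa-3,5-diene-1,2-diol | O[C@H]1[C@@H](O)C=CC=C1Br | starting material
2 | (1S,6S)-2-bromo-6-[(tert-butyldimethylsilyl)oxy]cyclohexa-2,4-dien-1-ol | O[C@H]1[C@@H](O[Si](C)(C)C(C)(C)C)C=CC=C1Br | intermediate
3 | (tributylstannyl)methanol | CCCC[Sn](CCCC)(CCCC)CO | starting material
4 | (1R,6S)-6-[(tert-butyldimethylsilyl)oxy]-2-(hydroxymethyl)cyclohexa-2,4-dien-1-ol | O[C@H]1[C@@H](O[Si](C)(C)C(C)(C)C)C=CC=C1CO | intermediate
5 | [(5S,6R)-5-[(tert-butyldimethylsilyl)oxy]-6-hydroxycyclohexa-1,3-dien-1-yl]methyl benzoate | O[C@H]1[C@@H](O[Si](C)(C)C(C)(C)C)C=CC=C1COC(=O)c1ccccc1 | intermediate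
6 | [(1S,2S,3S,6R)-3-[(tert-butyldimethylsilyl)oxy]-2-hydroxy-7-oxabicyclo[4.1.0]hept-4-en-1-yl]methyl benzoate | O[C@H]1[C@@H](O[Si](C)(C)C(C)(C)C)C=C[C@H]2O[C@@]12COC(=O)c1ccccc1 | intermediate
7 | benzoic acid | O=C(O)c1ccccc1 | starting material
8 | [(1S,2S,5S,6S)-2-(benzoyloxy)-5-[(tert-butyldimethylsilyl)oxy]-1,6-dihydroxycyclohex-3-en-1-yl]methyl benzoate | O[C@H]1[C@@H](O[Si](C)(C)C(C)(C)C)C=C[C@H](OC(=O)c2ccccc2)[C@]1(O)COC(=O)c1ccccc1 | intermediate
9 | [(1R,2S,5S,6S)-6-(acetyloxy)-2-(benzoyloxy)-5-[(tert-butyldimethylsilyl)oxy]-1-hydroxycyclohex-3-en-1-yl]methyl benzoate | CC(=O)O[C@H]1[C@@H](O[Si](C)(C)C(C)(C)C)C=C[C@H](OC(=O)c2ccccc2)[C@]1(O)COC(=O)c1ccccc1 | intermediate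
10 | [(1R,2S,5S,6S)-6-(acetyloxy)-2-(benzoyloxy)-1,5-dihydroxycyclohex-3-en-1-yl]methyl benzoate | CC(=O)O[C@H]1[C@@H](O)C=C[C@H](OC(=O)c2ccccc2)[C@]1(O)COC(=O)c1ccccc1 | intermediate
11 | [(1R,2S,5R,6S)-6-(acetyloxy)-2,5-bis(benzoyloxy)-1-hydroxycyclohex-3-en-1-yl]methyl benzoate | CC(=O)O[C@H]1[C@H](OC(=O)c2ccccc2)C=C[C@H](OC(=O)c2ccccc2)[C@]1(O)COC(=O)c1ccccc1 | target

**Step count**

Total steps: 8. Longest linear sequence: 8 steps (1 to 11).

**Steps most likely to fail**

Step 4 (key step). The vanadium centre may oxidise the C2 carbinol to the cross-conjugated dienone, or its Lewis acidity may trigger loss of water or silanol with aromatisation of the dienol, or open the new vinyl oxirane with tert-butanol. The fallback sets out from 4, so the benzoylation of step 3 is postponed, and uses reagent control through the primary C7 hydroxyl in place of substrate direction by C2–OH. A Katsuki–Sharpless asymmetric epoxidation (Ti(OiPr)4, D-(−)-diethyl tartrate, t-BuOOH, 4 Å molecular sieves, CH2Cl2, −20 °C) is run with the tartrate enantiomer whose facial preference for this 2,3-disubstituted allylic alcohol should fall on the C2–OH face, so that reagent and substrate bias reinforce each other. This should give (1S,2S,3S,6R)-3-[(tert-butyldimethylsilyl)oxy]-1-(hydroxymethyl)-7-oxabicyclo[4.1.0]hept-4-en-2-ol F1. Its primary hydroxyl is then benzoylated (BzCl, 2,4,6-collidine, CH2Cl2, −78 to −40 °C), and the route is rejoined at 6.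

Step 5. Benzoate may be diverted to conjugate attack at C4, the C6–O bond may ionise on titanium so that the configuration at C6 is lost, or titanium isopropoxide may transesterify the C7 benzoate. The fallback sets out from 6 and forms the C6–O bond with water instead of benzoate. Dilute-acid hydrolysis (HClO4 cat., THF–H2O, 0 °C) should open the protonated vinyl oxirane at allylic C6 anti to the ring oxygen and give [(1R,2S,5S,6S)-5-[(tert-butyldimethylsilyl)oxy]-1,2,6-trihydroxycyclohex-3-en-1-yl]methyl benzoate F2. The C6 hydroxyl (allylic, flanked by an sp2 carbon) is then benzoylated in preference to the C2 hydroxyl (flanked by the quaternary carbon and the cis silyl ether) and the tertiary C1 hydroxyl (BzCl, pyridine, CH2Cl2, −40 °C). The route is rejoined at 8.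

Step 8. The oxyphosphonium ion of the hindered allylic alcohol may be displaced with allylic transposition (attack at C5) or may eliminate, or the basic betaine may move the C2 acetyl group to C3 before activation occurs. The fallback sets out from 10 and separates activation from displacement. MsCl, Et3N, CH2Cl2, −20 °C should give [(1R,2S,5S,6S)-6-(acetyloxy)-2-(benzoyloxy)-1-hydroxy-5-[(methanesulfonyl)oxy]cyclohex-3-en-1-yl]methyl benzoate F3. This is displaced by caesium benzoate (CsO2CPh, 18-crown-6, toluene, 40 °C) in a direct SN2 reaction with inversion at C3. The route is rejoined at 11.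

**Further compounds**

F1 | step 4 | (1S,2S,3S,6R)-3-[(tert-butyldimethylsilyl)oxy]-1-(hydroxymethyl)-7-oxabicyclo[4.1.0]hept-4-en-2-ol | O[C@H]1[C@@H](O[Si](C)(C)C(C)(C)C)C=C[C@H]2O[C@@]12CO
F2 | step 5 | [(1R,2S,5S,6S)-5-[(tert-butyldimethylsilyl)oxy]-1,2,6-trihydroxycyclohex-3-en-1-yl]methyl benzoate | O[C@H]1[C@@H](O[Si](C)(C)C(C)(C)C)C=C[C@H](O)[C@]1(O)COC(=O)c1ccccc1
F3 | step 8 | [(1R,2S,5S,6S)-6-(acetyloxy)-2-(benzoyloxy)-1-hydroxy-5-[(methanesulfonyl)oxy]cyclohex-3-en-1-yl]methyl benzoate | CC(=O)O[C@H]1[C@@H](OS(C)(=O)=O)C=C[C@H](OC(=O)c2ccccc2)[C@]1(O)COC(=O)c1ccccc1
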